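**Plan**

- Retrosynthesis first cuts the two aryl–CH2 bonds C3'–C1'' (ring A) and C5–C1'' (ring B) together, leading back to the 4'-O- and 4-O-(1,1-dimethylallyl) ethers. This works because each prenyl-bearing carbon is ortho to a phenolic oxygen (O4', O4) whose other ortho carbon is either its symmetry twin (C5', ring A being symmetric about the C1'–C4' axis) or already oxygenated (C3).
- Next the two O–C(CH3)2 ether bonds are cut (back to a 1,1-dimethylpropargyl carbonate), and last the Cα–Cβ bond of the three-carbon linker (aldol), which separates a phloroacetophenone from protocatechualdehyde.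
- Forward: both aromatic rings are bought. The chain is joined by Claisen–Schmidt condensation, one hydrogenation saturates the linker and frees O4' and O4, both oxygens are tert-propargylated and semi-hydrogenated, the twofold [3,3] shift moves both C5 units from O to C, and the MOM groups come off last. No ring is formed at any stage.
- Stereochemistry: the target has no stereocentre and no stereogenic alkene. The only geometric element, the E-enone of the chalcone, is erased by hydrogenation.

Key step: step 10

Assumption: the commercial monohydrate of 2',4',6'-trihydroxyacetophenone is dried before use; primed locants refer to ring A (the acyl ring), unprimed ones to ring B.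

**Route**

Step 1
Reactants: 1 2',4',6'-trihydroxyacetophenone
Product: 2 4'-benzyloxy-2',6'-dihydroxyacetophenone
Conditions: BnBr (1.0 equiv), K2CO3 (1.0 equiv), acetone, reflux
Reagents that add atoms: benzyl bromide, BrCc1ccccc1
Why: Williamson etherification under limiting base: the 4'-OH, para to the acetyl group and outside the hydrogen-bonded chelate with the carbonyl, is the most acidic and most exposed phenol and should be alkylated first, any 2',4'-dibenzyl ether being removed by chromatography.

Step 2
Reactants: 2 4'-benzyloxy-2',6'-dihydroxyacetophenone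
Product: 3 4'-benzyloxy-2',6'-bis(methoxymethoxy)acetophenone
Conditions: NaH (2.4 equiv), MOMCl (2.4 equiv), DMF, 0 °C to rt
Reagents that add atoms: chloromethyl methyl ether, COCCl
Why: Williamson-type O-alkylation: NaH breaks the carbonyl chelate by turning both ortho phenols into sodium phenoxides, which displace chloride from the reactive α-chloro ether, while the benzyl ether is inert to base.

Step 3
Reactants: 4 3,4-dihydroxybenzaldehyde
Product: 5 4-benzyloxy-3-hydroxybenzaldehyde
Conditions: BnBr (1.05 equiv), NaHCO3, NaI (cat.), DMF, 40 °C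
Reagents that add atoms: benzyl bromide, BrCc1ccccc1
Why: Williamson etherification with a weak base: NaHCO3 ionises only the 4-OH, the more acidic phenol because its anion is conjugated with the para formyl group, and that phenoxide is benzylated (iodide catalysis by Finkelstein exchange).

Step 4
Reactants: 5 4-benzyloxy-3-hydroxybenzaldehyde
Product: 6 4-benzyloxy-3-(methoxymethoxy)benzaldehyde
Conditions: MOMCl, K2CO3, acetone, rt
Reagents that add atoms: chloromethyl methyl ether, COCCl
Why: Standard MOM protection (Williamson-type alkylation of the potassium phenoxide with the α-chloro ether), under which the aldehyde and the benzyl ether do not react.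

Step 5
Reactants: 3 4'-benzyloxy-2',6'-bis(methoxymethoxy)acetophenone; 6 4-benzyloxy-3-(methoxymethoxy)benzaldehyde
Product: 7 (E)-1-[4-(benzyloxy)-2,6-bis(methoxymethoxy)phenyl]-3-[4-(benzyloxy)-3-(methoxymethoxy)phenyl]prop-2-en-1-one
Conditions: KOH (50% aq.), EtOH, rt
Reagents that add atoms: none
Why: Claisen–Schmidt (crossed aldol) condensation: only the methyl ketone can enolise, the aldehyde is the only electrophile, and E1cB dehydration of the aldol gives the conjugated E-enone, all ether protecting groups being base-stable.

Step 6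
Reactants: 7 (E)-1-[4-(benzyloxy)-2,6-bis(methoxymethoxy)phenyl]-3-[4-(benzyloxy)-3-(methoxymethoxy)phenyl]prop-2-en-1-one
Product: 8 1-[4-hydroxy-2,6-bis(methoxymethoxy)phenyl]-3-[4-hydroxy-3-(methoxymethoxy)phenyl]propan-1-one
Conditions: H2 (1 atm), 10% Pd/C, EtOAc, rt
Reagents that add atoms: none
Why: Heterogeneous catalytic hydrogenation saturates the conjugated alkene and hydrogenolyses both benzyl ethers in one operation, while the MOM acetals and the ketone (twisted out of conjugation and shielded by two ortho substituents) should survive under neutral conditions.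

Step 7
Reactants: 9 2-methylbut-3-yn-2-ol
Product: 11 methyl 2-methylbut-3-yn-2-yl carbonate, via lithium 2-methylbut-3-yn-2-olate 10 (not isolated)
Conditions: n-BuLi (1.0 equiv), THF, −78 °C; then ClCO2Me, −78 °C to rt
Reagents that add atoms: methyl chloroformate, COC(=O)Cl; n-butyllithium, [Li]CCCC (its lithium remains only in intermediate 10)
Why: Acylation of a lithium alkoxide with a chloroformate: one equivalent of n-BuLi removes the hydroxyl proton in preference to the far less acidic alkyne C–H, and the tertiary alkoxide then attacks methyl chloroformate.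

Step 8
Reactants: 8 1-[4-hydroxy-2,6-bis(methoxymethoxy)phenyl]-3-[4-hydroxy-3-(methoxymethoxy)phenyl]propan-1-one; 11 methyl 2-methylbut-3-yn-2-yl carbonate
Product: 12 1-[2,6-bis(methoxymethoxy)-4-(2-methylbut-3-yn-2-yloxy)phenyl]-3-[3-(methoxymethoxy)-4-(2-methylbut-3-yn-2-yloxy)phenyl]propan-1-one
Conditions: 11 (3 equiv), CuCl2 (cat.), DBU (3 equiv), MeCN, 0 °C to rt
Reagents that add atoms: none
Why: Copper-catalysed propargylic etherification: the terminal alkyne of 11 forms a copper acetylide that expels methyl carbonate to give a copper allenylidene, and each DBU-generated phenoxide adds to its tertiary γ-carbon, a known way to aryl 1,1-dimethylpropargyl ethers that direct displacement cannot make.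

Step 9
Reactants: 12 1-[2,6-bis(methoxymethoxy)-4-(2-methylbut-3-yn-2-yloxy)phenyl]-3-[3-(methoxymethoxy)-4-(2-methylbut-3-yn-2-yloxy)phenyl]propan-1-one
Product: 13 1-[2,6-bis(methoxymethoxy)-4-(2-methylbut-3-en-2-yloxy)phenyl]-3-[3-(methoxymethoxy)-4-(2-methylbut-3-en-2-yloxy)phenyl]propan-1-one
Conditions: H2 (1 atm), Pd/CaCO3 poisoned with Pb(OAc)2 (Lindlar catalyst), quinoline, EtOAc, rt
Reagents that add atoms: none
Why: Lindlar semi-hydrogenation: the lead- and quinoline-poisoned palladium surface adds one equivalent of H2 to each terminal alkyne and binds the resulting alkene too weakly to reduce it further, leaving ketone, acetals and aryl ethers untouched.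

Step 10
Reactants: 13 1-[2,6-bis(methoxymethoxy)-4-(2-methylbut-3-en-2-yloxy)phenyl]-3-[3-(methoxymethoxy)-4-(2-methylbut-3-en-2-yloxy)phenyl]propan-1-one
Product: 14 1-[4-hydroxy-2,6-bis(methoxymethoxy)-3-(3-methylbut-2-en-1-yl)phenyl]-3-[4-hydroxy-3-(methoxymethoxy)-5-(3-methylbut-2-en-1-yl)phenyl]propan-1-one
Conditions: PhNEt2 (degassed), 140 °C, Ar
Reagents that add atoms: none
Why: Each aryl 1,1-dimethylallyl ether undergoes a concerted, suprafacial aromatic Claisen ([3,3] sigmatropic) shift through a six-membered chair-like transition state in which the O–C(CH3)2 bond breaks while the terminal CH2 bonds to the ortho ring carbon, and the resulting cyclohexa-2,4-dienone tautomerises to the phenol, so the allyl unit arrives inverted as a normal 3-methylbut-2-enyl group. The closest known reaction is the thermal ortho-Claisen rearrangement of aryl 1,1-dimethylallyl ethers to ortho-prenylphenols, which proceeds at lower temperature than that of primary allyl ethers because the tertiary C–O bond is weaker. No ring is closed and no stereocentre is created; two C–C bonds (C3'–C1'' on ring A, C5–C1'' on ring B) are formed, the two rings reacting independently in one pot. The selectivity required is positional: on ring A the two carbons ortho to O4' are equivalent because O2' and O6' carry the same MOM group, and on ring B only C5 can lead to a phenol, since a shift to the MOM-oxygenated C3 gives a dienone that cannot enolise and either reverts or passes by Cope shift to the equally blocked C1 and back. The basic amine solvent keeps the medium free of acid, which should suppress ionisation of the tertiary ethers to a prenyl cation (loss of isoprene, positional scrambling) and closure of the new ortho-prenylphenols to 2,2-dimethylchromans.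

Step 11
Reactants: 14 1-[4-hydroxy-2,6-bis(methoxymethoxy)-3-(3-methylbut-2-en-1-yl)phenyl]-3-[4-hydroxy-3-(methoxymethoxy)-5-(3-methylbut-2-en-1-yl)phenyl]propan-1-one
Product: 15 2',4',6',3,4-pentahydroxy-3',5-diprenyldihydrochalcone
Conditions: HCl (0.5 M in MeOH), rt to 40 °C
Reagents that add atoms: none
Why: Acid-catalysed transacetalisation (methanolysis) of the three MOM aryl ethers to dimethoxymethane; the two ethers ortho to the ketone cleave fastest, and in dilute acid near room temperature the trisubstituted alkenes should not be protonated fast enough for the neighbouring phenols to close chromans.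

**Compound list**

1 | 2',4',6'-trihydroxyacetophenone | CC(=O)c1c(O)cc(O)cc1O | starting material
2 | 4'-benzyloxy-2',6'-dihydroxyacetophenone | CC(=O)c1c(O)cc(OCc2ccccc2)cc1O | intermediate
3 | 4'-benzyloxy-2',6'-bis(methoxymethoxy)acetophenone | CC(=O)c1c(OCOC)cc(OCc2ccccc2)cc1OCOC | intermediate
4 | 3,4-dihydroxybenzaldehyde | O=Cc1ccc(O)c(O)c1 | starting material
5 | 4-benzyloxy-3-hydroxybenzaldehyde | O=Cc1ccc(OCc2ccccc2)c(O)c1 | intermediate
6 | 4-benzyloxy-3-(methoxymethoxy)benzaldehyde | O=Cc1ccc(OCc2ccccc2)c(OCOC)c1 | intermediate
7 | (E)-1-[4-(benzyloxy)-2,6-bis(methoxymethoxy)phenyl]-3-[4-(benzyloxy)-3-(methoxymethoxy)phenyl]prop-2-en-1-one | COCOc1cc(OCc2ccccc2)cc(OCOC)c1C(=O)/C=C/c1ccc(OCc2ccccc2)c(OCOC)c1 | intermediate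
8 | 1-[4-hydroxy-2,6-bis(methoxymethoxy)phenyl]-3-[4-hydroxy-3-(methoxymethoxy)phenyl]propan-1-one | COCOc1cc(O)cc(OCOC)c1C(=O)CCc1ccc(O)c(OCOC)c1 | intermediate
9 | 2-methylbut-3-yn-2-ol | CC(C)(O)C#C | starting material
10 | lithium 2-methylbut-3-yn-2-olate (not isolated) | [Li+].[O-]C(C)(C)C#C | intermediate
11 | methyl 2-methylbut-3-yn-2-yl carbonate | COC(=O)OC(C)(C)C#C | intermediate
12 | 1-[2,6-bis(methoxymethoxy)-4-(2-methylbut-3-yn-2-yloxy)phenyl]-3-[3-(methoxymethoxy)-4-(2-methylbut-3-yn-2-yloxy)phenyl]propan-1-one | C#CC(C)(C)Oc1cc(OCOC)c(C(=O)CCc2ccc(OC(C)(C)C#C)c(OCOC)c2)c(OCOC)c1 | intermediate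
13 | 1-[2,6-bis(methoxymethoxy)-4-(2-methylbut-3-en-2-yloxy)phenyl]-3-[3-(methoxymethoxy)-4-(2-methylbut-3-en-2-yloxy)phenyl]propan-1-one (Claisen precursor) | C=CC(C)(C)Oc1cc(OCOC)c(C(=O)CCc2ccc(OC(C)(C)C=C)c(OCOC)c2)c(OCOC)c1 | intermediate
14 | 1-[4-hydroxy-2,6-bis(methoxymethoxy)-3-(3-methylbut-2-en-1-yl)phenyl]-3-[4-hydroxy-3-(methoxymethoxy)-5-(3-methylbut-2-en-1-yl)phenyl]propan-1-one (Claisen product) | CC(C)=CCc1cc(CCC(=O)c2c(OCOC)cc(O)c(CC=C(C)C)c2OCOC)cc(OCOC)c1O | intermediate
15 | 2',4',6',3,4-pentahydroxy-3',5-diprenyldihydrochalcone | CC(C)=CCc1cc(CCC(=O)c2c(O)cc(O)c(CC=C(C)C)c2O)cc(O)c1O | target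

**Step count**

Total: 11 steps. Longest linear sequence: 8 steps (1, 2, 5, 6, 8, 9, 10, 11 from compound 1; equally 3, 4, 5, 6, 8, 9, 10, 11 from compound 4).

**Steps most likely to fail**

Step 10. The tertiary allyl ethers may fragment (loss of isoprene, returning the free phenols) instead of rearranging, or only one of the two rings may rearrange cleanly. The fallback sets out from 8 and keeps the twofold ortho-Claisen shift but uses primary allyl ethers, which cannot ionise, and adds the two methyl groups afterwards. Both phenols of 8 are allylated with allyl bromide and K2CO3 in acetone to give 1-[2,6-bis(methoxymethoxy)-4-(prop-2-en-1-yloxy)phenyl]-3-[3-(methoxymethoxy)-4-(prop-2-en-1-yloxy)phenyl]propan-1-one F1. Heating F1 in PhNEt2 at about 195 °C should deliver, with the same positional control (C3'/C5' equivalent, C3 blocked), 1-[4-hydroxy-2,6-bis(methoxymethoxy)-3-(prop-2-en-1-yl)phenyl]-3-[4-hydroxy-3-(methoxymethoxy)-5-(prop-2-en-1-yl)phenyl]propan-1-one F2. Olefin cross-metathesis of F2 with excess 2-methylbut-2-ene and second-generation Grubbs catalyst, (H2IMes)(PCy3)Cl2Ru=CHPh, in CH2Cl2 at 40 °C converts both allyl groups into prenyl groups and returns to the route at 14.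

Step 9. Over-reduction of one or both terminal alkenes would give tert-pentyl ethers that cannot rearrange and are hard to separate from 13. The fallback sets out from 8, bypasses 12 and forms the tertiary allyl ethers directly by palladium-catalysed allylic etherification. Commercial 2-methylbut-3-en-2-ol is deprotonated with n-BuLi in THF at −78 °C to lithium 2-methylbut-3-en-2-olate F3 (not isolated), which is quenched with methyl chloroformate to give methyl 2-methylbut-3-en-2-yl carbonate F4. Treating 8 with F4 and Pd(PPh3)4 (zerovalent palladium) in THF at 0 °C should give, by kinetic attack of each phenoxide at the more substituted terminus of the 1,1-dimethyl-π-allyl palladium complex, the bis(1,1-dimethylallyl) ether, returning to the route at 13.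

Step 11. Acid may protonate the prenyl alkenes so that the neighbouring phenols close 2,2-dimethylchroman rings before the slowest MOM ether (O3 on ring B) is cleaved. The fallback sets out from 12 and moves the acid step to the alkyne stage, where neither an alkene nor a readily ionised tertiary allyl ether is present. Methanolic HCl at rt removes the three MOM groups to give 1-[2,6-dihydroxy-4-(2-methylbut-3-yn-2-yloxy)phenyl]-3-[3-hydroxy-4-(2-methylbut-3-yn-2-yloxy)phenyl]propan-1-one F5. Lindlar semi-hydrogenation (H2, Pd/CaCO3 poisoned with Pb(OAc)2, quinoline, EtOAc) gives 1-[2,6-dihydroxy-4-(2-methylbut-3-en-2-yloxy)phenyl]-3-[3-hydroxy-4-(2-methylbut-3-en-2-yloxy)phenyl]propan-1-one F6. The same twofold Claisen rearrangement in degassed PhNEt2 at 140 °C then acts on the free triphenol (ring A still symmetric, C3 still blocked by its hydroxyl) and returns to the route at 15 without acid ever meeting a prenyl group.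

**Further compounds**

F1 | step 10 | 1-[2,6-bis(methoxymethoxy)-4-(prop-2-en-1-yloxy)phenyl]-3-[3-(methoxymethoxy)-4-(prop-2-en-1-yloxy)phenyl]propan-1-one | C=CCOc1cc(OCOC)c(C(=O)CCc2ccc(OCC=C)c(OCOC)c2)c(OCOC)c1
F2 | step 10 | 1-[4-hydroxy-2,6-bis(methoxymethoxy)-3-(prop-2-en-1-yl)phenyl]-3-[4-hydroxy-3-(methoxymethoxy)-5-(prop-2-en-1-yl)phenyl]propan-1-one | C=CCc1cc(CCC(=O)c2c(OCOC)cc(O)c(CC=C)c2OCOC)cc(OCOC)c1O
F3 | step 9 | lithium 2-methylbut-3-en-2-olate | [Li+].[O-]C(C)(C)C=C
F4 | step 9 | methyl 2-methylbut-3-en-2-yl carbonate | COC(=O)OC(C)(C)C=C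
F5 | step 11 | 1-[2,6-dihydroxy-4-(2-methylbut-3-yn-2-yloxy)phenyl]-3-[3-hydroxy-4-(2-methylbut-3-yn-2-yloxy)phenyl]propan-1-one | C#CC(C)(C)Oc1cc(O)c(C(=O)CCc2ccc(OC(C)(C)C#C)c(O)c2)c(O)c1
F6 | step 11 | 1-[2,6-dihydroxy-4-(2-methylbut-3-en-2-yloxy)phenyl]-3-[3-hydroxy-4-(2-methylbut-3-en-2-yloxy)phenyl]propan-1-one | C=CC(C)(C)Oc1cc(O)c(C(=O)CCc2ccc(OC(C)(C)C=C)c(O)c2)c(O)c1
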